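Past 3.00 h, Monday's left-handed product reads 46%, 45%, 46%, which stands within the scatter of 1.5 percentage points. So the decision for the next flask is what a partner charge buys by 4.0 h: excess, or conversion.

| flask | left-handed substrate | right-handed substrate | partner | remark | time |
|---|---|---|---|---|---|
| Monday's | 0.10 M | 0.10 M | 0.20 M | run made earlier |  |
| Wednesday's | 0.10 M | 0.10 M | 0.45 M | run made earlier |  |
| flask | 0.10 M | 0.10 M | 0.300 M |  | 4.0 h |

| run | time / h | left-handed product / % | right-handed product / % | left-handed substrate / % |
|---|---|---|---|---|
| Monday's | 0.833 | 29 | 11 | 26 |
| Monday's | 1.50 | 32 | 18 | 23 |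
| Monday's | 2.50 | 43 | 21 | 17 |
| Monday's | 3.00 | 46 | 20 | 18 |
| Monday's | 4.00 | 45 | 20 | 16 |
| Monday's | 5.00 | 46 | 22 | 17 |
| Wednesday's | 0.833 | 47 | 23 | 15 |
| Wednesday's | 1.50 | 49 | 28 | 14 |
| Wednesday's | 2.50 | 55 | 29 | 7 |
| Wednesday's | 3.00 | 58 | 31 | 8 |
| Wednesday's | 4.00 | 58 | 31 | 5 |
| Wednesday's | 5.00 | 60 | 32 | 4 |

(scatter of a reading: 1.5 percentage points)

1. excess of left-handed product over right-handed product in the product at 12 min
2. excess of left-handed product over right-handed product in the product at 4.0 h
3. part of the left-handed substrate and right-handed substrate charged together that has reacted at 4.0 h

- partner is single-handed; left-handed substrate and right-handed substrate are mirror images of each other, charged as a racemate, each of them at the stated concentration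
- steps under discussion: partner -> decomposition product; partner <-> dormant form; left-handed substrate <-> right-handed substrate; partner + left-handed substrate -> left-handed product; 2 partner -> self-condensation product; partner + right-handed substrate -> right-handed product
- an excess is the difference of the two amounts in percent of their sum
- an excess is below zero if the other one leads
- the handed part of partner does not stay in what it makes, so the products of the two hands are mirror images too

We take as zero of the scale a partner blind to hand, which makes both products equally from level substrates. Wednesday's left-handed product reaches 60% at 5.00 h, more than the half of the charge that was left-handed, so right-handed substrate turns into left-handed (a dynamic kinetic resolution). By balance, Wednesday's right-handed substrate at 4.00 h is 6.00% against 5% left-handed. While the two stand level, partner multiplies both rates alike, and the products keep one ratio.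

Monday's excess at 4.00 h reads 38.5%, and Wednesday's, at twice the partner, reads 30.3%. Their mean is E = 34.4%, the run excess: the excess of the product collected by 4.00 h, averaged over the two partner charges. The first readings, 45.0% and 34.3%, lie on either side of it, so we expect E at 12 min and at 4.0 h alike, and we charge 0.300 M for conversion, not for excess.

The forecast, calling this a “partial dynamic resolution”, gives 45% at 12 min, above our E, then 34% and 79% reacted at 4.0 h.

The flask gives 35.7%, 34.4% and 79.7%, so its early excess stands 1.3 points from E.

    partner → decomposition product (k = 1.40 × 10⁻⁴ min⁻¹)
    partner ⇌ dormant form (K = 0.260, k = 0.300 min⁻¹)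
    left-handed substrate ⇌ right-handed substrate (k = 0.0340 min⁻¹)
    partner + left-handed substrate → left-handed product (k = 0.160 M⁻¹ min⁻¹)
    2 partner → self-condensation product (k = 0.0420 M⁻¹ min⁻¹)
    partner + right-handed substrate → right-handed product (k = 0.0700 M⁻¹ min⁻¹)

A neighbouring flask with 0.51 M of partner tests E again: it holds 60.3% left-handed and 31.3% right-handed product at 4.0 h, an excess of 31.7% against E's 34.4%, with 91.6% reacted.

(The numbers in the tables were generated by integration for substances that don't exist, noise included.)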